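**Retrosynthetic overview**
- The two quinone C–OMe bonds are disconnected last (C–O; dehydrogenative C–H methoxylation with methanol), giving the bis(indolyl)benzoquinone.
- The two indole C3–quinone bonds are disconnected next, giving two molecules of 2-(1,1-dimethylallyl)indole and p-benzoquinone.
- The indole C2–C(quaternary) bond is disconnected to indole and B-prenyl-9-BBN (reverse prenylation through 3-chloroindole).
- B-prenyl-9-BBN comes from 9-BBN and 3-methylbuta-1,2-diene.
- No ring is built: the indole and quinone rings are bought intact and only decorated.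

Assumption: the target as drawn has no stereocentre and no configurationally defined axis, so it is achiral and the route needs no enantiocontrol.

**Step 1**
Reactants: 1 9-borabicyclo[3.3.1]nonane (9-BBN, commercial dimer, 0.5 equiv of dimer); 2 3-methylbuta-1,2-diene (1.1 equiv)
Product: 3 B-prenyl-9-BBN [9-(3-methylbut-2-en-1-yl)-9-borabicyclo[3.3.1]nonane]
Conditions: THF, 0 °C → rt, 3 h, Ar; solution used directly
Reagents that add atoms: none
Why: Hydroboration of the unsubstituted terminal C=C of the 1,1-disubstituted allene places boron on the CH2 terminus and hydrogen on the central carbon, giving the allylic (prenyl) borane; the slight excess of allene leaves no B–H; no stereocentre is formed.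

**Step 2**
Reactants: 4 indole; 3 B-prenyl-9-BBN (2 equiv)
Product: 7 2-(2-methylbut-3-en-2-yl)-1H-indole, via 3-chloro-1H-indole 5 (not isolated), via N-boryl chloroindoline adduct 6 (not isolated)
Conditions: NCS (1.05 equiv), THF, 0 °C; then Et3N (2 equiv), 3 (THF solution), −78 °C → rt; aq. NaHCO3
Reagents that add atoms: none
Why: Reverse prenylation by C2-allylboration of a C3-chlorinated indole: the boron-bound 3H-tautomer of 5 is attacked at C2 through a six-membered transition state with allylic transposition (SE2′), which delivers the 1,1-dimethylallyl group, and Et3N-assisted loss of HCl from 6 rearomatises, so the two transient stereocentres of 6 are destroyed.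

**Step 3**
Reactants: 7 2-(2-methylbut-3-en-2-yl)-1H-indole (2.1 equiv); 8 1,4-benzoquinone (3.0 equiv in total)
Product: 12 2,5-bis[2-(2-methylbut-3-en-2-yl)-1H-indol-3-yl]-1,4-benzoquinone, via mono(indolyl)hydroquinone 9 (not isolated), via mono(indolyl)quinone 10 (not isolated), via bis(indolyl)hydroquinone 11 (not isolated)
Conditions: Bi(OTf)3 (5 mol%), MeCN, 0 °C, 8 (1.0 equiv); then 8 (2.0 equiv) in portions, rt
Reagents that add atoms: none
Why: Acid-catalysed Friedel–Crafts-type Michael addition of indole C3 to the quinone, each hydroquinone adduct being dehydrogenated by further benzoquinone (fast quinone/hydroquinone redox exchange); the second indole enters at C5 because the first indolyl group deactivates the C4 carbonyl as a vinylogous amide, leaving the β-carbon of the C1 enone the most electrophilic site; no stereocentre is formed.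

**Step 4**
Reactants: 12 2,5-bis[2-(2-methylbut-3-en-2-yl)-1H-indol-3-yl]-1,4-benzoquinone
Product: 16 2,5-dimethoxy-3,6-bis[2-(2-methylbut-3-en-2-yl)-1H-indol-3-yl]-1,4-benzoquinone (the target), via monomethoxy hydroquinone 13 (not isolated), via monomethoxy quinone 14 (not isolated), via dimethoxy hydroquinone 15 (not isolated)
Conditions: Sc(OTf)3 (10 mol%), chloranil (2.2 equiv), MeOH/ClCH2CH2Cl 1:1, 3 Å MS, 50 °C
Reagents that add atoms: methanol, CO
Why: Proposed new method: Lewis-acid-catalysed dehydrogenative double C–H methoxylation of a 2,5-diarylquinone, in which Sc(OTf)3 binds a quinone carbonyl, methanol adds oxa-Michael fashion to the only free β-carbon (C3, then C6), tautomerisation to the aromatic methoxyhydroquinone (13, then 15) makes the normally reversible addition irreversible, and chloranil (no C–H site, not attacked by the C2/C3-blocked indoles, a stronger oxidant than either electron-rich hydroquinone) returns each adduct to the quinone level (14, then 16) so no substrate is sacrificed as hydrogen acceptor; the near-orthogonal twist of the hindered indolyl groups limits their deactivating donation into the quinone, addition at the indolyl-bearing carbons is reversible and unproductive, and the closest known reaction types are the ZnCl2-mediated addition of methanol to p-benzoquinone (giving 2,5-dimethoxy-p-benzoquinone), the Thiele–Winter acetoxylation and the oxidative amination of quinones; no stereocentre is formed.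

**Compound list**
1 | 9-borabicyclo[3.3.1]nonane (9-BBN, monomer drawn; used as dimer) | B1C2CCCC1CCC2 | starting material
2 | 3-methylbuta-1,2-diene | C=C=C(C)C | starting material
3 | B-prenyl-9-BBN, 9-(3-methylbut-2-en-1-yl)-9-borabicyclo[3.3.1]nonane | CC(C)=CCB1C2CCCC1CCC2 | intermediate
4 | indole | c1ccc2[nH]ccc2c1 | starting material
5 | 3-chloro-1H-indole | Clc1c[nH]c2ccccc12 | intermediate (not isolated)
6 | 9-[3-chloro-2-(2-methylbut-3-en-2-yl)indolin-1-yl]-9-borabicyclo[3.3.1]nonane (racemic, relative configuration not controlled and lost in the next event) | C=CC(C)(C)C1C(Cl)c2ccccc2N1B1C3CCCC1CCC3 | intermediate (not isolated)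
7 | 2-(2-methylbut-3-en-2-yl)-1H-indole | C=CC(C)(C)c1cc2ccccc2[nH]1 | intermediate
8 | 1,4-benzoquinone | O=C1C=CC(=O)C=C1 | starting material
9 | 2-[2-(2-methylbut-3-en-2-yl)-1H-indol-3-yl]benzene-1,4-diol | C=CC(C)(C)c1[nH]c2ccccc2c1-c1cc(O)ccc1O | intermediate (not isolated)
10 | 2-[2-(2-methylbut-3-en-2-yl)-1H-indol-3-yl]-1,4-benzoquinone | C=CC(C)(C)c1[nH]c2ccccc2c1C1=CC(=O)C=CC1=O | intermediate (not isolated)
11 | 2,5-bis[2-(2-methylbut-3-en-2-yl)-1H-indol-3-yl]benzene-1,4-diol | C=CC(C)(C)c1[nH]c2ccccc2c1-c1cc(O)c(-c2c(C(C)(C)C=C)[nH]c3ccccc23)cc1O | intermediate (not isolated)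
12 | 2,5-bis[2-(2-methylbut-3-en-2-yl)-1H-indol-3-yl]-1,4-benzoquinone | C=CC(C)(C)c1[nH]c2ccccc2c1C1=CC(=O)C(c2c(C(C)(C)C=C)[nH]c3ccccc23)=CC1=O | intermediate
13 | 3-methoxy-2,5-bis[2-(2-methylbut-3-en-2-yl)-1H-indol-3-yl]benzene-1,4-diol | C=CC(C)(C)c1[nH]c2ccccc2c1-c1c(OC)c(O)c(-c2c(C(C)(C)C=C)[nH]c3ccccc23)cc1O | intermediate (not isolated)
14 | 3-methoxy-2,5-bis[2-(2-methylbut-3-en-2-yl)-1H-indol-3-yl]-1,4-benzoquinone | C=CC(C)(C)c1[nH]c2ccccc2c1C1=C(OC)C(=O)C(c2c(C(C)(C)C=C)[nH]c3ccccc23)=CC1=O | intermediate (not isolated)
15 | 3,6-dimethoxy-2,5-bis[2-(2-methylbut-3-en-2-yl)-1H-indol-3-yl]benzene-1,4-diol | C=CC(C)(C)c1[nH]c2ccccc2c1-c1c(OC)c(O)c(-c2c(C(C)(C)C=C)[nH]c3ccccc23)c(OC)c1O | intermediate (not isolated)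
16 | 2,5-dimethoxy-3,6-bis[2-(2-methylbut-3-en-2-yl)-1H-indol-3-yl]-1,4-benzoquinone | C=CC(C)(C)c1[nH]c2ccccc2c1C1=C(OC)C(=O)C(c2c(C(C)(C)C=C)[nH]c3ccccc23)=C(OC)C1=O | target

**Step count**
Total steps: 4. Longest linear sequence: 4 (steps 1 → 2 → 3 → 4).

**Steps most likely to fail and their fallbacks**

Step 4 (the proposed new step). The risk is that C3/C6 of 12, flanked by a bulky indolyl group and made electron-richer by it, resists methanol addition, or that acid damages the 1,1-dimethylallyl groups. The fallback uses known haloquinone chemistry; it sets out from 7 and comes back to the route at 16. Acid-promoted conjugate addition of 7 (1 equiv) to commercial 2,5-dichloro-1,4-benzoquinone (conc. HCl, THF) followed by DDQ gives 2,5-dichloro-3-[2-(2-methylbut-3-en-2-yl)-1H-indol-3-yl]-1,4-benzoquinone F3. A second addition of 7 under the same conditions, again finished with DDQ, gives 2,5-dichloro-3,6-bis[2-(2-methylbut-3-en-2-yl)-1H-indol-3-yl]-1,4-benzoquinone F4; the chlorines fix the regiochemistry. NaOH in MeOH at reflux replaces both chlorides by addition–elimination and, after acidification, gives 2,5-dihydroxy-3,6-bis[2-(2-methylbut-3-en-2-yl)-1H-indol-3-yl]-1,4-benzoquinone F5. O-Methylation of this vinylogous acid with MeI and K2CO3 in DMF gives 16. The C–O bonds are still formed last, but by substitution of chloride instead of hydrogen.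

Step 3. The risk is a mixture of mono- and bis-adducts (or some 2,6-isomer), because the indole can also attack the benzoquinone that is meant to act as hydrogen acceptor. The fallback replaces the one-pot transfer-dehydrogenation cascade by two separate C–C bond formations with isolation and an external, non-electrophilic oxidant; it sets out from 7 and 8 and comes back at 12. Indole 7 (1.0 equiv) and 8 (2.2 equiv, deliberately in excess) in AcOH give the mono(indolyl)quinone 10, which is now isolated and purified. Then 10 and 7 (1.1 equiv) with catalytic H2SO4 in THF give the hydroquinone 11, which is oxidised in a separate operation with Ag2CO3 on Celite to 12. This fallback makes no compound outside the list (F0).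

Step 2. The risk is that 3-chloroindole decomposes or that its N–H simply protonolyses the allylborane. The fallback builds the indole ring de novo by a modified Madelung synthesis; it sets out from no numbered compound of the route but from commercial o-toluidine and 2,2-dimethylbut-3-enoic acid (replacing 1–6), and comes back at 7. The acid and SOCl2 give 2,2-dimethylbut-3-enoyl chloride F1, which acylates o-toluidine (Et3N, CH2Cl2) to N-(2-methylphenyl)-2,2-dimethylbut-3-enamide F2. n-BuLi (3 equiv) in THF, 0 °C → rt, forms the N,C-dianion, whose benzylic carbanion closes onto the amide carbonyl and dehydrates to 7.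

**Further compounds**
F1 | step 2 | 2,2-dimethylbut-3-enoyl chloride | C=CC(C)(C)C(Cl)=O
F2 | step 2 | N-(2-methylphenyl)-2,2-dimethylbut-3-enamide | C=CC(C)(C)C(=O)Nc1ccccc1C
F0 | step 3 | none | none
F3 | step 4 | 2,5-dichloro-3-[2-(2-methylbut-3-en-2-yl)-1H-indol-3-yl]-1,4-benzoquinone | C=CC(C)(C)c1[nH]c2ccccc2c1C1=C(Cl)C(=O)C=C(Cl)C1=O
F4 | step 4 | 2,5-dichloro-3,6-bis[2-(2-methylbut-3-en-2-yl)-1H-indol-3-yl]-1,4-benzoquinone | C=CC(C)(C)c1[nH]c2ccccc2c1C1=C(Cl)C(=O)C(c2c(C(C)(C)C=C)[nH]c3ccccc23)=C(Cl)C1=O
F5 | step 4 | 2,5-dihydroxy-3,6-bis[2-(2-methylbut-3-en-2-yl)-1H-indol-3-yl]-1,4-benzoquinone | C=CC(C)(C)c1[nH]c2ccccc2c1C1=C(O)C(=O)C(c2c(C(C)(C)C=C)[nH]c3ccccc23)=C(O)C1=O
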